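The route rests on cutting both bonds at the central ester carbonyl carbon. One is the C–C bond to alkene carbon C2 of the 2-(angeloyloxymethyl)but-2-enoyl unit. The other is the C–O bond to the benzylic oxygen on C1 of the propyl chain of benzene ring A. The feature exploited is the C2=C3 alkene whose C4 methyl sits cis to that carbonyl, an isomerisation-prone geometry that maps onto a configurationally stable Z-alkenyl iodide. A single palladium-catalysed carbonylation joins iodide, CO and alcohol with retention, so no activated Z-acid is ever handled. Its precursors are (Z)-2-iodobut-2-enyl angelate and the (S)-1-arylpropanol whose phenol is masked as a TBS ether.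

Key step: step 6

Assumption: (−)-DAIB is taken to direct ethyl transfer to the Si face of the silylated aldehyde as it does for benzaldehyde. The CIP ranking at the carbinol carbon (O > aryl > ethyl > H) is the same, so the descriptor is S.

Design remarks:
- **Vulnerable product.** The coupled product is a Baylis–Hillman-type allylic ester. It is more open than the iodide itself to ionisation by zerovalent palladium and to SN2′ attack by nucleophilic amines.
- **Countermeasures in the coupling.** The iodide is used in excess with the alcohol limiting, the base is hindered i-Pr2NEt (no DMAP, DABCO or Et3N), and the solvent is non-polar.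
- **Angelate installation.** The angelate is introduced by a Mitsunobu reaction, so angelic acid acts only as an oxygen nucleophile and its acyl carbon is never activated.

Step 1
Reactants: 1 (E)-crotonaldehyde
Product: 2 (Z)-2-iodobut-2-enal
Conditions: I2, K2CO3, DMAP (cat.), THF–H2O (1:1), 0 °C to rt; aq. Na2S2O3 wash
Reagents that add atoms: iodine, II
Why: The DMAP-catalysed α-iodination of enals (a Baylis–Hillman-type sequence of conjugate addition, enolate iodination and elimination) is established for simple acyclic enals, and the elimination should leave the C4 methyl trans to the formyl group and therefore cis to iodine, which is the Z isomer.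

Step 2
Reactants: 2 (Z)-2-iodobut-2-enal
Product: 3 (Z)-2-iodobut-2-en-1-ol
Conditions: NaBH4, CeCl3·7H2O, MeOH, 0 °C
Reagents that add atoms: none
Why: The Luche reduction delivers hydride 1,2 to the aldehyde only, and neither the C–I bond nor the alkene geometry is affected at 0 °C.

Step 3
Reactants: 3 (Z)-2-iodobut-2-en-1-ol; 4 angelic acid
Product: 6 (Z)-2-iodobut-2-en-1-yl (Z)-2-methylbut-2-enoate, via alkoxyphosphonium angelate 5 (not isolated)
Conditions: PPh3, DIAD (added last), THF, 0 °C to rt
Reagents that add atoms: none
Why: The Mitsunobu esterification activates the primary allylic alcohol as alkoxyphosphonium ion 5 and uses angelate only as an oxygen nucleophile in an SN2 displacement, so the angeloyl carbonyl is never activated and its Z alkene has no pathway to the tiglate.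

Step 4
Reactants: 7 3-hydroxy-4,5-dimethoxybenzaldehyde
Product: 8 3-(tert-butyldimethylsilyloxy)-4,5-dimethoxybenzaldehyde
Conditions: TBSCl, imidazole, DMF, rt
Reagents that add atoms: tert-butyldimethylsilyl chloride, CC(C)(C)[Si](C)(C)Cl
Why: Imidazole-promoted silylation masks the phenol, which would otherwise consume the zinc reagent in step 5 and compete with the carbinol as the nucleophile in step 6.

Step 5
Reactants: 8 3-(tert-butyldimethylsilyloxy)-4,5-dimethoxybenzaldehyde; 9 diethylzinc
Product: 11 (S)-1-[3-(tert-butyldimethylsilyloxy)-4,5-dimethoxyphenyl]propan-1-ol, via EtZn alkoxide 10 (not isolated)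
Conditions: Et2Zn (2 equiv, hexanes), (−)-DAIB [(2S)-3-exo-(dimethylamino)isoborneol, 5 mol%], toluene, 0 °C; then sat. aq. NH4Cl
Reagents that add atoms: diethylzinc, CC[Zn]CC
Why: In this amino-alcohol-catalysed enantioselective dialkylzinc addition the (−)-DAIB zinc chelate assembles aldehyde and Et2Zn in a dinuclear transition state that should deliver ethyl to the Si face of the formyl group, setting the S carbinol centre under catalyst control while the uncatalysed background addition is negligible at 0 °C.

Step 6
Reactants: 6 (Z)-2-iodobut-2-en-1-yl (Z)-2-methylbut-2-enoate; 11 (S)-1-[3-(tert-butyldimethylsilyloxy)-4,5-dimethoxyphenyl]propan-1-ol; 12 carbon monoxide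
Product: 15 (S)-1-[3-(tert-butyldimethylsilyloxy)-4,5-dimethoxyphenyl]propyl (Z)-2-{[(Z)-2-methylbut-2-enoyl]oxymethyl}but-2-enoate, via alkenyl-PdI(Xantphos) complex 13 (not isolated), via acyl-PdI(Xantphos) complex 14 (not isolated)
Conditions: 6 (1.5 equiv), 11 (1.0 equiv), CO (1 atm), Pd(OAc)2 (5 mol%), Xantphos (6 mol%), i-Pr2NEt (2 equiv), 4 Å MS, toluene (0.5 M in 11), 50 °C
Reagents that add atoms: carbon monoxide, [C-]#[O+]
Why: Zerovalent palladium formed in situ inserts into the C(sp2)–I bond of 6 with retention to give 13, migratory insertion of CO converts it into acyl complex 14, and alcohol 11, assisted by i-Pr2NEt, cleaves 14 at the acyl carbon through its oxygen, which releases 15 and returns the catalyst. The closest known reaction type is the palladium-catalysed alkoxycarbonylation of alkenyl iodides, which preserves alkene geometry and is also practised with secondary alcohols as the limiting partner. No ring closes and no stereocentre is created: both Z alkenes are carried over because neither undergoes a reversible addition, and the S centre survives because only the O–H bond of 11, never its benzylic C–O bond, is broken. The selectivity needed is insertion at C–I rather than ionisation of an allylic angelate, and it is secured by the far higher rate of alkenyl C–I insertion, the π-acidic CO atmosphere that lowers the nucleophilicity of zerovalent palladium, the non-polar solvent and the modest temperature. Because 15 is a Baylis–Hillman-type allylic ester that ionises more easily than 6, the iodide is kept in excess so that the catalyst always finds a faster partner, and the amine is hindered and non-nucleophilic so that neither SN2′ loss of angelate nor conjugate-addition Z-to-E isomerisation can begin. The wide-bite-angle diphosphine keeps the catalyst active under one atmosphere of CO and speeds the ester-forming event, high concentration and molecular sieves favour capture by 11 over adventitious water, and fast CO insertion outruns 5-exo carbopalladation of the trisubstituted angelate alkene.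

Step 7
Reactants: 15 (S)-1-[3-(tert-butyldimethylsilyloxy)-4,5-dimethoxyphenyl]propyl (Z)-2-{[(Z)-2-methylbut-2-enoyl]oxymethyl}but-2-enoate
Product: 16 (S)-1-(3-hydroxy-4,5-dimethoxyphenyl)propyl (Z)-2-{[(Z)-2-methylbut-2-enoyl]oxymethyl}but-2-enoate (CNP0282120.1)
Conditions: TBAF (1.1 equiv), AcOH (1.3 equiv), THF, 0 °C, short reaction time
Reagents that add atoms: none
Why: Fluoride-induced cleavage of an aryl silyl ether is fast at 0 °C, and the acetic acid buffer protonates the phenolate as it forms, so that neither ester is transacylated, the allylic angelate is not displaced and the acid-ionisable benzylic C–O bond sees no strong acid.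

Compound list
1 | (E)-crotonaldehyde, (E)-but-2-enal | C/C=C/C=O | starting material
2 | (Z)-2-iodobut-2-enal (methyl cis to iodine, trans to CHO) | C/C=C(I)/C=O | intermediate
3 | (Z)-2-iodobut-2-en-1-ol | C/C=C(I)/CO | intermediate
4 | angelic acid, (Z)-2-methylbut-2-enoic acid | C/C=C(/C)C(=O)O | starting material
5 | [(Z)-2-iodobut-2-en-1-yloxy]triphenylphosphonium (Z)-2-methylbut-2-enoate (not isolated) | C/C=C(I)/CO[P+](c1ccccc1)(c1ccccc1)c1ccccc1.C/C=C(/C)C(=O)[O-] | intermediate
6 | (Z)-2-iodobut-2-en-1-yl (Z)-2-methylbut-2-enoate | C/C=C(/C)C(=O)OC/C(=C/C)I | intermediate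
7 | 3-hydroxy-4,5-dimethoxybenzaldehyde | O=Cc1cc(O)c(OC)c(OC)c1 | starting material
8 | 3-(tert-butyldimethylsilyloxy)-4,5-dimethoxybenzaldehyde | O=Cc1cc(O[Si](C)(C)C(C)(C)C)c(OC)c(OC)c1 | intermediate
9 | diethylzinc | CC[Zn]CC | starting material
10 | ethylzinc (S)-1-[3-(tert-butyldimethylsilyloxy)-4,5-dimethoxyphenyl]propan-1-olate (not isolated) | CC[Zn]O[C@@H](CC)c1cc(O[Si](C)(C)C(C)(C)C)c(OC)c(OC)c1 | intermediate
11 | (S)-1-[3-(tert-butyldimethylsilyloxy)-4,5-dimethoxyphenyl]propan-1-ol | O[C@@H](CC)c1cc(O[Si](C)(C)C(C)(C)C)c(OC)c(OC)c1 | intermediate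
12 | carbon monoxide | [C-]#[O+] | starting material
13 | (Xantphos)Pd(I)[(Z)-1-(angeloyloxy)but-2-en-2-yl], methyl cis to palladium (not isolated; dative P–Pd bonds written charge-separated) | C/C=C(/C)C(=O)OC/C(=C/C)[Pd-2]1(I)[P+](c2ccccc2)(c2ccccc2)c2cccc3c2Oc2c(cccc2[P+]1(c1ccccc1)c1ccccc1)C3(C)C | intermediate
14 | (Xantphos)Pd(I)[(Z)-2-(angeloyloxymethyl)but-2-enoyl] (not isolated; dative P–Pd bonds written charge-separated) | C/C=C(/C)C(=O)OC/C(=C/C)C(=O)[Pd-2]1(I)[P+](c2ccccc2)(c2ccccc2)c2cccc3c2Oc2c(cccc2[P+]1(c1ccccc1)c1ccccc1)C3(C)C | intermediate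
15 | (S)-1-[3-(tert-butyldimethylsilyloxy)-4,5-dimethoxyphenyl]propyl (Z)-2-{[(Z)-2-methylbut-2-enoyl]oxymethyl}but-2-enoate | C/C=C(/C)C(=O)OC/C(=C/C)C(=O)O[C@@H](CC)c1cc(O[Si](C)(C)C(C)(C)C)c(OC)c(OC)c1 | intermediate
16 | (S)-1-(3-hydroxy-4,5-dimethoxyphenyl)propyl (Z)-2-{[(Z)-2-methylbut-2-enoyl]oxymethyl}but-2-enoate | C/C=C(/C)C(=O)OC/C(=C/C)C(=O)O[C@@H](CC)c1cc(O)c(OC)c(OC)c1 | target

Total step count: 7. Longest linear sequence: 5 steps (1, 2, 3, 6, 7). The arene branch runs over 4 steps (4, 5, 6, 7).

Steps most likely to fail

1. **Step 6.**
   - What may go wrong: capture of the acylpalladium by a hindered secondary alcohol used in stoichiometric amount may be slow. That would give zerovalent palladium time to ionise an allylic angelate, with loss or transposition of the angelate and erosion of the Z geometry.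
   - Fallback (sets out from 3 and 11, comes back at 15): the order of bond formation is changed so that no allylic ester is present while palladium is.
   - Alcohol 3 is silylated (TESCl, imidazole, CH2Cl2) to (Z)-triethyl[(2-iodobut-2-en-1-yl)oxy]silane F1. Its silyloxy group is not a leaving group for palladium or amines, so a larger excess, more heat and a higher CO pressure become admissible.
   - Alkoxycarbonylation of F1 with 11 should give (S)-1-[3-(tert-butyldimethylsilyloxy)-4,5-dimethoxyphenyl]propyl (Z)-2-[(triethylsilyloxy)methyl]but-2-enoate F2.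
   - AcOH–THF–H2O at rt removes the primary alkyl TES ether, while the aryl TBS ether, which resists mild acid, stays. This gives (S)-1-[3-(tert-butyldimethylsilyloxy)-4,5-dimethoxyphenyl]propyl (Z)-2-(hydroxymethyl)but-2-enoate F3.
   - A Mitsunobu esterification of F3 with angelic acid 4 (PPh3, DIAD, THF, 0 °C) then leads to 15.

2. **Step 5.**
   - What may go wrong: insufficient facial selectivity, for instance through competing uncatalysed or zinc-alkoxide-promoted ethyl transfer to the aldehyde.
   - Fallback (sets out from 8, comes back at 11): the centre is set by reduction instead of alkylation.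
   - EtMgBr (THF, −78 °C) gives racemic 1-[3-(tert-butyldimethylsilyloxy)-4,5-dimethoxyphenyl]propan-1-ol F4.
   - Dess–Martin periodinane (NaHCO3, CH2Cl2) gives 1-[3-(tert-butyldimethylsilyloxy)-4,5-dimethoxyphenyl]propan-1-one F5.
   - Asymmetric transfer hydrogenation with RuCl[(S,S)-TsDPEN](p-cymene) in HCO2H–Et3N should give 11. The S,S catalyst is the one that converts aryl alkyl ketones into S carbinols.

3. **Step 3.**
   - What may go wrong: SN2′ attack of angelate at C3 of the allyl unit, phosphine-induced Z-to-E drift of the angelate, or laborious separation of a small non-polar ester from the Mitsunobu residues.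
   - Fallback (sets out from 3, comes back at 6): the redox condensation is replaced by a discrete halide and a carboxylate alkylation, with no phosphine present while the angelate is.
   - PBr3 (Et2O, 0 °C) converts 3 into (Z)-1-bromo-2-iodobut-2-ene F6.
   - Angelic acid 4 and Cs2CO3 in DMF give caesium (Z)-2-methylbut-2-enoate F7, which is O-alkylated by F6 at rt to give 6.

Further compounds
F1 | step 6 | (Z)-triethyl[(2-iodobut-2-en-1-yl)oxy]silane | C/C=C(I)/CO[Si](CC)(CC)CC
F2 | step 6 | (S)-1-[3-(tert-butyldimethylsilyloxy)-4,5-dimethoxyphenyl]propyl (Z)-2-[(triethylsilyloxy)methyl]but-2-enoate | CC[Si](CC)(CC)OC/C(=C/C)C(=O)O[C@@H](CC)c1cc(O[Si](C)(C)C(C)(C)C)c(OC)c(OC)c1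
F3 | step 6 | (S)-1-[3-(tert-butyldimethylsilyloxy)-4,5-dimethoxyphenyl]propyl (Z)-2-(hydroxymethyl)but-2-enoate | OC/C(=C/C)C(=O)O[C@@H](CC)c1cc(O[Si](C)(C)C(C)(C)C)c(OC)c(OC)c1
F4 | step 5 | racemic 1-[3-(tert-butyldimethylsilyloxy)-4,5-dimethoxyphenyl]propan-1-ol | CCC(O)c1cc(O[Si](C)(C)C(C)(C)C)c(OC)c(OC)c1
F5 | step 5 | 1-[3-(tert-butyldimethylsilyloxy)-4,5-dimethoxyphenyl]propan-1-one | CCC(=O)c1cc(O[Si](C)(C)C(C)(C)C)c(OC)c(OC)c1
F6 | step 3 | (Z)-1-bromo-2-iodobut-2-ene | C/C=C(I)/CBr
F7 | step 3 | caesium (Z)-2-methylbut-2-enoate | C/C=C(/C)C(=O)[O-].[Cs+]
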